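All runs are simulated with made-up constants; scatter was added.

If the oak flask has gone flat, the first question is what a further wait can give: the asked flask is oak carried on.

in all of them: impurity 6.5 mM

| charge | substrate | reagent | free catalyst | temperature | remark | time |
|---|---|---|---|---|---|---|
| oak | 3 M | 1.5 M | 6 mM | 100 °C | the very flask that is asked about, followed so far |  |
| larch | 3 M | 1.5 M | 3 mM | 85 °C | run made earlier |  |
| flask | 3.0 M | 1.50 M | 6.0 mM | 100 °C |  | 5.0 h |

| oak: time / min | oak: product / % | larch: time / min | larch: product / % |
|---|---|---|---|
| 12.0 | 24.4 | 2.00 | 1.7 |
| 40.0 | 27.4 | 5.00 | 3.5 |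
| 60.0 | 31.5 | 8.00 | 5.9 |
| 90.0 | 28.7 | 12.0 | 7.4 |
| 150 | 29.9 | 20.0 | 8.8 |
| 180 | 29.7 | 25.0 | 8.7 |
| 240 | 28.4 | 30.0 | 10.9 |

(standard deviation of a reading: 1 percentage point)

- north-east: at 5.0 h raise the temperature by 25 K, then wait 2.5 h
- west: at 5.0 h take out 90% of the product then present, then wait 2.5 h
- south: at 5.0 h add free catalyst, 100% of the amount charged, then wait 2.5 h
- north: change nothing and wait 2.5 h more

- product taken out counts as made
- steps under discussion: substrate + free catalyst <-> catalyst intermediate A; reagent + catalyst intermediate A -> catalyst intermediate B; catalyst intermediate B <-> free catalyst + product; free catalyst + impurity -> spent catalyst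
- additions bring no volume worth counting

- product, in percent of the substrate first charged, at 5.0 h
- which option adds most product ("none" when 2 percentage points or less is all one gets) (north-east / west / south / north / none)
- product present, with what was taken out counted in, in percent of the substrate first charged, after west
- product present, with what was taken out counted in, in percent of the substrate first charged, after south

Substrate and free catalyst bind reversibly to catalyst intermediate A, reagent turns that into catalyst intermediate B, and this releases product and free catalyst reversibly. Free catalyst and impurity go irreversibly to spent catalyst.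

How much has the oak flask made? Its readings from 40.0 min on average 29.3%, and that is my figure for 5.0 h.

What does the charge allow? Reagent is used one for one with substrate, so the ceiling is 50.0%, and oak should still hold 0.622 M of reagent.

Then why flat? Impurity charged minus free catalyst charged is 0.500 mM: the impurity excess. The loss step takes one impurity per free catalyst, so in the oak flask, where the impurity charge is the larger, the loss step can turn the catalyst charged into spent catalyst with impurity over.

Couldn't the oak flask simply have reached an equilibrium? That is the weak spot. Larch, with half the catalyst and an excess of 3.50 mM, reads 10.9% at 30.0 min, but larch is colder, so this is a hint and no proof.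

And the options? Waiting, heating or taking out product give a stopped round nothing, so I expect 29.3% after west. South adds 6.00 mM, and with the excess paid 5.50 mM stands. Oak made 24.4% in 12.0 min, so that catalyst needs roughly 11.1 min for the remaining reagent. The rate will sink as reagent falls, but 2.5 h is far longer, so I say 50.0% after south.

The forecast gives 29.3% now, south as best, 29.3% after west and 48% after south, a little below my figure. Its grounds: “Waiting, heating or removing product therefore gains nothing”.

The flask gives 30.8% at 5.0 h, and south adds 19 percentage points, while north adds 0 points. West ends at 30.8%, south at 50.0%.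

    substrate + free catalyst ⇌ catalyst intermediate A (K = 0.172 M⁻¹, k = 0.261 M⁻¹ s⁻¹, Ea = 60.0 kJ mol⁻¹, ΔH = −18.0 kJ mol⁻¹)
    reagent + catalyst intermediate A → catalyst intermediate B (k = 12.6 M⁻¹ s⁻¹, Ea = 65.0 kJ mol⁻¹)
    catalyst intermediate B ⇌ free catalyst + product (K = 8.83 M, k = 3.96 s⁻¹, Ea = 86.0 kJ mol⁻¹, ΔH = 42.0 kJ mol⁻¹)
    free catalyst + impurity → spent catalyst (k = 1.61 M⁻¹ s⁻¹, Ea = 67.0 kJ mol⁻¹)
    (constants at 100 °C)

The loss of free catalyst with impurity is the largest single effect on this stop: struck out of the asked flask, product at 5.0 h goes from 30.8% to 50.0%, and south's gain falls from 19 points to −0.024 points. The excess of 0.500 mM is 7.69% of the impurity charge, and the flask holds 7.7% at 300 min. For the neighbour charged with 1.50 mM, the excess is 5.00 mM, or 76.9% of the charge; that neighbour stops at 3.85% product and keeps 77% of its impurity.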